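## Structural features

The target is one cyclohexane ring in which every ring carbon carries oxygen: C1 (quaternary, bearing the C7 methylene and its benzoate) and C6 share an oxirane, C2 and C3 carry acetates, C4 and C5 carry free hydroxyls. The six stereocentres C1 to C6 are contiguous. With β defined as the ring face on which C7 stands, the oxirane oxygen and O2 are α (cis to each other), and from there the oxygens alternate (O3 β, O4 α, O5 β), so O2 to O5 are all trans. The fragile points are acyl migration among O2 to O5, acid opening of the trisubstituted oxirane with help from the neighbouring benzoate, and base-induced epoxide migration, because the C5 hydroxyl is anti to the oxirane. The real difficulty is to fix the absolute configuration of a fully oxygenated ring with a quaternary centre and to tell six oxygens apart without long protecting-group traffic. C1 and C4 lie on a mirror plane of the ring skeleton, so a 2,3:5,6-bis-oxirane with a C4 carbonyl and a C1 hydroxyl anti to both oxiranes is meso and already holds all seven carbons and every ring oxygen except O2. The key step uses this: migration of the C1 oxygen onto C6 breaks the symmetry, builds the C1–C6 oxirane and releases O5 with the relative configuration of the target.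

## Logic of the disconnections

14 to 13: the O4–Si and O5–Si bonds are cut last. Only the two hydroxyls that must stay unacylated are masked, so 13 has no free hydroxyl that could shift an acetate or attack the oxirane. The forward step needs a fluoride source that never generates an alkoxide.

13 to 12: the O3–acetyl bond is cut. The two acetates have different origins, and O3 is the oxygen left behind by an oxirane. The forward step is acylation of a hindered secondary hydroxyl.

12 to 11: the C2–O2 bond is cut and O3 is reconnected to C2 as a β oxirane. Anti addition of acetate from the α face gives the 2α,3β pattern in one step, and two stereocentres collapse into one oxirane. The forward step must direct the nucleophile to C2 and not to C3 or C6.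

11 to 10: the two O–Si bonds are cut. The silyl groups are control elements for the opening, not only protection. The forward step must silylate both hydroxyls without disturbing two oxiranes.

10 to 9: the C4–H bond is cut (reduction). C4 becomes a carbonyl carbon on the future mirror plane. The forward step must deliver hydride to the β face, against the intrinsic bias, under the direction of the free C5 hydroxyl.

9 to 8: the O1–C6 bond is cut and O5 is rejoined to C6. This is the key disconnection. It turns a compound with five stereocentres into a meso compound, so the whole absolute-configuration problem becomes one catalyst-controlled choice between C6 and C2. The forward step needs that choice, and it needs the product to be taken on before it reverts.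

8 to 7: the O1–Si bond is cut. The free tertiary hydroxyl would steer epoxidation to the wrong face and would rearrange without control under base, so it is released last and under acid.

7 to 5 (through 6): the four C–O bonds of the two oxiranes are cut. This gives an achiral, planar cross-conjugated dienone. The forward step needs both peroxide additions to occur anti to the silyloxy group.

5 to 4: the O1–Si bond is cut. The forward step is silylation of a tertiary, doubly allylic hydroxyl.

4 to 3: the C1–O1 bond is cut, which restores the aromatic ring. All seven carbons of 14 are then present in a simple phenol. The forward step must add water at the para carbon and spare the benzylic ester.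

3 to 1 and 2: the O7–benzoyl bond is cut. The benzoate of the target is carried from the first step, so no late differentiation of the primary oxygen is needed. The forward step must acylate the alcohol and not the phenol.

## Other disconnections considered

Alternative 1: The cut is the C1–C2 ring bond. In the forward sense the acyclic ketoaldehyde A1, made from a hexonolactone of the chiral pool, is treated with SmI2 (divalent samarium) in THF. The C2 aldehyde and the C1 ketone couple as ketyls and close the carbocycle as the cis-1,2-diol A2.
- In its favour: the reaction class is established for sugar-derived dicarbonyls. The samarium-bridged diol is expected cis and anti to the flanking alkoxy groups, which is what A2 requires. C3 to C6 come from the sugar with known absolute configuration.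
- Where it is better than the chosen plan: the absolute configuration does not depend on an untested catalyst, and O1 and O2 are cis directly, so no inversion at C2 by an external nucleophile is needed.
- Against it here: A1 needs four different protecting groups and an estimated eight to ten steps. After A2 the C6 oxygen, which is β, must be made a leaving group in the presence of O5 and displaced by O1. The ether on O7 must be exchanged for benzoate, O2 and O3 acetylated, and O4 and O5 freed.
- Comparison: on structure it builds a ring the chosen plan gets free from an arene. On mechanism it is the safer key step. On step economy it is roughly twice as long.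

Alternative 2: The cut is the pair of α-face bonds C1–O and C4–O. In the forward sense the cyclohexa-1,3-diene A3, already carrying the trans diacetate and the benzoate, takes up singlet oxygen (tetraphenylporphyrin, light, O2) across C1 and C4 to give the endoperoxide A4.
- In its favour: one step sets the quaternary C1 and C4 with both oxygens on the same face.
- Where it is better than the chosen plan: the C2/C3 diacetate is in place from the start, so the regioselective oxirane opening of step 9 has no counterpart.
- Where it is equal: the known isomerisation of A4 with Co(TPP) (divalent cobalt) should give the syn bis-oxirane A5, which must then take water at C5 only, from the β face. That is an oxirane-opening regiochemistry question of the same kind as step 9.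
- Against it here: the acetates on C2 (α) and C3 (β) flank the two diene termini on opposite faces, so the facial course of the cycloaddition is not secured. A3 is a trans-dihydroarene diol derivative that aromatises easily and would need its own enantioselective synthesis, so the absolute-configuration problem is only moved.
- Comparison: on mechanism the key step is precedented where the chosen one is not. On step economy it is shorter after the key step (about three steps against five) but probably longer overall once A3 is counted.

Alternative 3: The cut is the pair of cis bonds C1–O and C2–O. In the forward sense whole cells of Ralstonia eutropha B9 add both atoms of O2 to benzoic acid A6 and give the (1S,2R)-diol acid A7.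
- In its favour: a single enantiomer with established absolute configuration, O1 and O2 cis on the α face as in the target, and C7 present at the acid oxidation level.
- Where it is better than the chosen plan: the absolute configuration rests on a proven biotransformation, and the cis O1/O2 relationship needs no inversion at C2.
- Where it is equal: the C1–C6 oxirane would most simply arise from a β oxirane at C5–C6 by the same epoxide migration, there diastereospecific. The trans oxygenation of C3/C4 raises an opening-regiochemistry problem comparable to step 9.
- Against it here: four more oxygens must be placed on the diene with face and regiocontrol. A7 is acid-labile (it rearomatises by dehydration) and comes from fermentation with a mutant strain, not from a catalogue. The acid must be reduced and benzoylated.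
- Comparison: on structure it starts one oxidation step ahead at C1/C2 and behind at C3 to C6. On mechanism it is safer in the stereo-defining step. On step economy it is estimated at twelve to fourteen steps, comparable to or slightly longer than the chosen plan.

Key step: step 6

Remarks on the chemistry

- Locants follow the target: C1 is the quaternary ring carbon carrying C7, C6 is the other oxirane carbon of 14, β is the ring face on which C7 stands and α the opposite face. "salen" is the N,N'-bis(3,5-di-tert-butylsalicylidene)-trans-1,2-cyclohexanediaminate ligand.
- Catalyst: which antipode of the cobalt catalyst leads to 9 and which to its mirror image cannot be predicted. The enantiomer of the complex is chosen so that 9 is formed.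
- Structures: the configurations of 8, 9 and 14 were checked against each other. Both oxiranes of 8 are β and its hydroxyl α, and attack of O1 on C6 leads to 9 with the C1, C5 and C6 configuration of 14. No structure needed correction.
- Correction to the first step: an acid chloride with base would acylate the phenoxide first, and a 4-(acyloxymethyl)phenoxide expels carboxylate to a quinone methide. The benzoate is therefore introduced enzymatically, without base.
- Corrections after the key step: an α,β-epoxy ketone is not reliably opened at its β carbon by a carboxylic acid beside a more acid-labile trisubstituted oxirane; a β-acetoxy ketone would be carried through a basic acetylation; and hydride delivery to a ketone flanked by two β oxygens is expected from the α face, the wrong one. The ketone is therefore reduced first under direction by the C5 hydroxyl, and the oxirane is opened afterwards on a ketone-free, fully protected intermediate.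
- Precursor design: the skeleton of 8 is kept. The improvement is that 8 is released from a triethylsilyl ether by acidic fluoride and never meets base, since its alkoxide would rearrange without the catalyst to racemic material. Its C4 carbonyl is kept on purpose as the acceptor for the directed reduction of step 7.

## Route

Step 1
Reactants: 1 4-hydroxybenzyl alcohol; 2 vinyl benzoate
Product: 3 4-hydroxybenzyl benzoate
Conditions: Novozym 435 (immobilised Candida antarctica lipase B), TBME/THF, 40 °C
Reagents that add atoms: none
Why: Lipase-catalysed transesterification with an enol ester acylates the primary benzylic hydroxyl and leaves the phenol alone, and the released enol tautomerises to acetaldehyde, so the step is irreversible; no base is present, so the product cannot expel benzoate to a quinone methide.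

Step 2
Reactants: 3 4-hydroxybenzyl benzoate
Product: 4 (1-hydroxy-4-oxocyclohexa-2,5-dien-1-yl)methyl benzoate
Conditions: PhI(OAc)2, MeCN/H2O (3:1), 0 °C
Reagents that add atoms: water, O
Why: Oxidative dearomatisation of a para-substituted phenol with PhI(OAc)2 (trivalent iodine): water adds to the para carbon of the aryloxy-iodane and gives the para-quinol; the weakly acidic medium is tolerated by the benzylic ester.

Step 3
Reactants: 4 (1-hydroxy-4-oxocyclohexa-2,5-dien-1-yl)methyl benzoate
Product: 5 [4-oxo-1-(triethylsilyloxy)cyclohexa-2,5-dien-1-yl]methyl benzoate
Conditions: TESOTf, 2,6-lutidine, CH2Cl2, −78 °C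
Reagents that add atoms: triethylsilyl trifluoromethanesulfonate, CC[Si](CC)(CC)OS(=O)(=O)C(F)(F)F
Why: Silyl triflate silylation of a tertiary alcohol under lutidine buffering; the silyl ether removes hydrogen-bond delivery of peroxide to the α face and shields that face.

Step 4
Reactants: 5 [4-oxo-1-(triethylsilyloxy)cyclohexa-2,5-dien-1-yl]methyl benzoate
Product: 7 meso [2β,3β:5β,6β-diepoxy-4-oxo-1α-(triethylsilyloxy)cyclohexyl]methyl benzoate, via racemic mono-epoxy enone 6 (not isolated)
Conditions: t-BuOOH (anhydrous, decane), DBU, CH2Cl2, 0 °C to rt
Reagents that add atoms: tert-butyl hydroperoxide, CC(C)(C)OO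
Why: Weitz–Scheffer nucleophilic epoxidation of both enone units: the peroxide anion adds to each β carbon antiperiplanar to the C1–O bond and away from the silyl group, so both oxiranes form on the β face, cis to C7; the second addition follows the same bias and the product is meso with C2, C3, C5 and C6 set relative to C1.

Step 5
Reactants: 7 meso [2β,3β:5β,6β-diepoxy-4-oxo-1α-(triethylsilyloxy)cyclohexyl]methyl benzoate
Product: 8 meso (2β,3β:5β,6β-diepoxy-1α-hydroxy-4-oxocyclohexyl)methyl benzoate
Conditions: HF·pyridine, pyridine/THF, 0 °C
Reagents that add atoms: none
Why: Acidic fluoride cleaves the triethylsilyl ether without forming an alkoxide, so the tertiary hydroxyl is freed without uncatalysed epoxide migration; benzoate, ketone and the electron-poor oxiranes are inert to buffered HF·pyridine at this temperature.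

Step 6
Reactants: 8 meso (2β,3β:5β,6β-diepoxy-1α-hydroxy-4-oxocyclohexyl)methyl benzoate
Product: 9 (1α,6α:2β,3β-diepoxy-5β-hydroxy-4-oxocyclohexyl)methyl benzoate
Conditions: (salen)Co(OTf) (5 mol %, trivalent cobalt, used as whichever enantiomer delivers 9), 4 Å MS, TBME, −20 °C; cold filtration through silica, used at once
Reagents that add atoms: none
Why: Proposed new method: the cationic trivalent cobalt centre binds the oxygen of one enantiotopic oxirane (a second catalyst molecule may hold the tertiary hydroxyl as a cobalt alkoxide), and O1, already antiperiplanar to the C6–O bond, attacks C6 from the α face while the displaced oxygen stays on C5; this is a Payne rearrangement under chiral Lewis acid catalysis, and the closest known reaction type is the cobalt–salen-catalysed enantioselective intramolecular opening of meso-epoxides by tethered alcohols. The new oxirane closes in the 3-exo-tet mode. C6 is inverted stereospecifically by the backside attack, C5 keeps its oxygen with retention, and C1 becomes stereogenic with its configuration fixed only by which of the two mirror-related oxiranes the catalyst activates. The step therefore needs selection between the enantiotopic carbons C6 and C2, which rests on the catalyst alone. Chemoselectivity is secured by the substrate: the C1 hydroxyl is the only nucleophile, it lies anti to both oxiranes after step 4, and attack at C5 would need a four-membered ring. The ketone is a spectator, but it makes 9 an α-ketol with a β oxirane, so no base is allowed and the cold filtrate goes straight into step 7. Because the rearrangement is reversible and the mirror-image products interconvert through 8, conversion is stopped before equilibrium is approached.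

Step 7
Reactants: 9 (1α,6α:2β,3β-diepoxy-5β-hydroxy-4-oxocyclohexyl)methyl benzoate
Product: 10 (1α,6α:2β,3β-diepoxy-4α,5β-dihydroxycyclohexyl)methyl benzoate
Conditions: Me4NBH(OAc)3, MeCN/AcOH (1:1), −30 °C
Reagents that add atoms: none
Why: Hydroxyl-directed triacetoxyborohydride reduction (Saksena–Evans): the C5 hydroxyl exchanges onto boron and hydride is delivered within the complex to the β face of C4, so the new hydroxyl is α, trans to O5; oxiranes and esters are inert to this reagent, and removing the ketone ends the base sensitivity of 9.

Step 8
Reactants: 10 (1α,6α:2β,3β-diepoxy-4α,5β-dihydroxycyclohexyl)methyl benzoate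
Product: 11 [1α,6α:2β,3β-diepoxy-4α,5β-bis(tert-butyldimethylsilyloxy)cyclohexyl]methyl benzoate
Conditions: TBSOTf, 2,6-lutidine, CH2Cl2, −78 to 0 °C
Reagents that add atoms: tert-butyldimethylsilyl trifluoromethanesulfonate, CC(C)(C)[Si](C)(C)OS(=O)(=O)C(F)(F)F
Why: Silyl triflate silylation of both secondary hydroxyls; it removes the free C5 hydroxyl that could reverse the migration and installs the two bulky groups that steer step 9.

Step 9
Reactants: 11 [1α,6α:2β,3β-diepoxy-4α,5β-bis(tert-butyldimethylsilyloxy)cyclohexyl]methyl benzoate
Product: 12 [2α-acetoxy-1α,6α-epoxy-3β-hydroxy-4α,5β-bis(tert-butyldimethylsilyloxy)cyclohexyl]methyl benzoate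
Conditions: CsOAc, AcOH, DMF, 70 °C
Reagents that add atoms: acetic acid (acetate delivered from CsOAc), CC(=O)O
Why: SN2 opening of an oxirane by carboxylate with trans-diaxial (Fürst–Plattner) course: C1 is quaternary, while C3 and C6 each have a silyloxy group on the neighbouring carbon on the very face the nucleophile must use, and the trans silyl ethers favour the diaxial half-chair in which α attack at C2 is the chair-like path. Inversion at C2 gives the 2α acetate and leaves the 3β hydroxyl; the acid buffer protonates the alkoxide before silyl migration can start.

Step 10
Reactants: 12 [2α-acetoxy-1α,6α-epoxy-3β-hydroxy-4α,5β-bis(tert-butyldimethylsilyloxy)cyclohexyl]methyl benzoate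
Product: 13 [2α,3β-diacetoxy-1α,6α-epoxy-4α,5β-bis(tert-butyldimethylsilyloxy)cyclohexyl]methyl benzoate
Conditions: Ac2O, pyridine, DMAP (cat.), CH2Cl2, 0 °C to rt
Reagents that add atoms: acetic anhydride, CC(=O)OC(C)=O
Why: DMAP-catalysed acetylation of the only free hydroxyl; no ketone is present, so no β-acyloxy elimination can occur, and the oxirane is inert to these conditions.

Step 11
Reactants: 13 [2α,3β-diacetoxy-1α,6α-epoxy-4α,5β-bis(tert-butyldimethylsilyloxy)cyclohexyl]methyl benzoate
Product: 14 (2α,3β-diacetoxy-1α,6α-epoxy-4α,5β-dihydroxycyclohexyl)methyl benzoate
Conditions: HF·pyridine, pyridine/THF, 0 °C to rt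
Reagents that add atoms: none
Why: Fluoride-mediated cleavage of both silyl ethers in a buffered acidic medium; no alkoxide forms, so neither acetyl migration to O4 nor epoxide migration from O5 is triggered, and trisubstituted oxiranes are known to survive these conditions.

## Compound list

1 | 4-hydroxybenzyl alcohol | OCc1ccc(O)cc1 | starting material
2 | vinyl benzoate | C=COC(=O)c1ccccc1 | starting material
3 | 4-hydroxybenzyl benzoate | O=C(OCc1ccc(O)cc1)c1ccccc1 | intermediate
4 | (1-hydroxy-4-oxocyclohexa-2,5-dien-1-yl)methyl benzoate | O=C1C=CC(O)(COC(=O)c2ccccc2)C=C1 | intermediate
5 | [4-oxo-1-(triethylsilyloxy)cyclohexa-2,5-dien-1-yl]methyl benzoate | O=C1C=CC(O[Si](CC)(CC)CC)(COC(=O)c2ccccc2)C=C1 | intermediate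
6 | racemic [5β,6β-epoxy-4-oxo-1α-(triethylsilyloxy)cyclohex-2-en-1-yl]methyl benzoate (one enantiomer drawn; not isolated) | O1[C@H]2C(=O)C=C[C@@](O[Si](CC)(CC)CC)(COC(=O)c3ccccc3)[C@@H]12 | intermediate
7 | meso [2β,3β:5β,6β-diepoxy-4-oxo-1α-(triethylsilyloxy)cyclohexyl]methyl benzoate | O1[C@H]2C(=O)[C@H]3O[C@H]3[C@@](O[Si](CC)(CC)CC)(COC(=O)c3ccccc3)[C@@H]12 | intermediate
8 | meso (2β,3β:5β,6β-diepoxy-1α-hydroxy-4-oxocyclohexyl)methyl benzoate | O1[C@H]2C(=O)[C@H]3O[C@H]3[C@@](O)(COC(=O)c3ccccc3)[C@@H]12 | intermediate
9 | (1α,6α:2β,3β-diepoxy-5β-hydroxy-4-oxocyclohexyl)methyl benzoate | O1[C@H]2C(=O)[C@@H](O)[C@@H]3O[C@]3(COC(=O)c3ccccc3)[C@@H]12 | intermediate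
10 | (1α,6α:2β,3β-diepoxy-4α,5β-dihydroxycyclohexyl)methyl benzoate | O1[C@H]2[C@H](O)[C@@H](O)[C@@H]3O[C@]3(COC(=O)c3ccccc3)[C@@H]12 | intermediate
11 | [1α,6α:2β,3β-diepoxy-4α,5β-bis(tert-butyldimethylsilyloxy)cyclohexyl]methyl benzoate | O1[C@H]2[C@H](O[Si](C)(C)C(C)(C)C)[C@@H](O[Si](C)(C)C(C)(C)C)[C@@H]3O[C@]3(COC(=O)c3ccccc3)[C@@H]12 | intermediate
12 | [2α-acetoxy-1α,6α-epoxy-3β-hydroxy-4α,5β-bis(tert-butyldimethylsilyloxy)cyclohexyl]methyl benzoate | O[C@H]1[C@H](O[Si](C)(C)C(C)(C)C)[C@@H](O[Si](C)(C)C(C)(C)C)[C@@H]2O[C@]2(COC(=O)c2ccccc2)[C@@H]1OC(C)=O | intermediate
13 | [2α,3β-diacetoxy-1α,6α-epoxy-4α,5β-bis(tert-butyldimethylsilyloxy)cyclohexyl]methyl benzoate | CC(=O)O[C@H]1[C@H](O[Si](C)(C)C(C)(C)C)[C@@H](O[Si](C)(C)C(C)(C)C)[C@@H]2O[C@]2(COC(=O)c2ccccc2)[C@@H]1OC(C)=O | intermediate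
14 | (2α,3β-diacetoxy-1α,6α-epoxy-4α,5β-dihydroxycyclohexyl)methyl benzoate, CNP0171674.1 | CC(=O)O[C@H]1[C@H](O)[C@@H](O)[C@@H]2O[C@]2(COC(=O)c2ccccc2)[C@@H]1OC(C)=O | target

## Step count and risks

Total step count: 11. Longest linear sequence: 11 steps (from 1 to 14).

Least certain steps, the one beyond known chemistry first:

**Step 6.** Discrimination between the enantiotopic oxiranes may be poor. The enantiomeric purity may erode by reversal through 8. The α-ketol product may chelate and inhibit the catalyst. The Lewis acid may promote opening of the new oxirane by the neighbouring benzoate.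
Fallback (resolution in place of desymmetrisation): the fallback sets out from 8. A classical base-mediated Payne rearrangement (catalytic DBU, CH2Cl2, −40 °C, quenched with AcOH) should give 9 together with the mirror image of 9 F1. The mixture is reduced as in step 7 to 10 together with the mirror image of 10 F2. Lipase-catalysed acetylation (Burkholderia cepacia lipase, vinyl acetate, TBME) then serves as a kinetic resolution. The enzyme preparation is chosen by screening so that the mirror-image diol is the one acylated, expected at the less hindered O4, to the 4-O-acetate of the mirror image of 10 F3. Unreacted 10 is separated and the route is rejoined at 10.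

**Step 9.** The acetate may attack C3 or C6 if the diaxial conformer is not dominant. Conversion may be sluggish at a carbon flanked by a fully substituted centre. A silyl group may migrate from O4 to the freed O3.
Fallback (electronic control by the ketone in place of steric and conformational control): the fallback sets out from 9.
- Silylation (TBSOTf, 2,6-lutidine) gives the 5-O-silyl ether of 9 F4.
- Acid-mediated opening (AcOH, Sc(OTf)3 cat., CH2Cl2, 0 °C) follows; under acid, substitution at the carbon α to a carbonyl is disfavoured, so acetate should enter at the β carbon C2 and give the 2α-acetoxy-3β-hydroxy ketone F5.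
- Acetylation without DMAP (Ac2O, pyridine, 0 °C) gives the 2α,3β-diacetoxy ketone F6.
- HF·pyridine frees O5 to give the 5β-hydroxy ketone F7.
- Directed reduction as in step 7 (Me4NBH(OAc)3) delivers hydride to the β face of C4 and rejoins the route at 14.

**Step 4.** Peroxide may add syn to the silyloxy group at one or both enones, giving chiral or all-syn isomers in place of the meso compound.
Fallback (hydrogen-bond delivery in place of steric shielding): the fallback sets out from 5. Methanolysis of the benzoate (K2CO3, MeOH, 0 °C) gives 4-(hydroxymethyl)-4-(triethylsilyloxy)cyclohexa-2,5-dienone F8. Hydroxyl-directed nucleophilic epoxidation (t-BuOOH, benzyltrimethylammonium hydroxide, THF, 0 °C) should deliver both oxygens to the face of the free hydroxymethyl group and give the meso bis-epoxy alcohol F9. Benzoylation (BzCl, pyridine) rejoins the route at 7.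

**Step 7.** Undirected hydride delivery to the less hindered α face may compete and give the C4 epimer, or the ketol may revert before it is reduced.
Fallback (catalyst control in place of substrate direction): the fallback sets out from 9. Noyori transfer hydrogenation with the matching antipode of RuCl(p-cymene)[(S,S)-TsDPEN] (divalent ruthenium) in HCO2H/Et3N (5:2) should impose β-face delivery. It rejoins the route at 10, and no new compound arises (F0).

**Step 2.** The oxidation may suffer from ortho attack, over-oxidation, or transfer of the benzoyl group to the tertiary oxygen through participation of the ester.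
Fallback (spiro-epoxide route): the fallback sets out from 1 and also replaces step 1. Adler–Becker oxidation (NaIO4, H2O/MeCN, 0 °C) gives 1-oxaspiro[2.5]octa-4,7-dien-6-one F10. Its oxirane is opened at the methylene carbon with benzoic acid buffered by CsO2CPh in DMF, which rejoins the route at 4.

## Further compounds

F1 | step 6 | mirror image of 9 | O1[C@@H]2C(=O)[C@H](O)[C@H]3O[C@@]3(COC(=O)c3ccccc3)[C@H]12
F2 | step 6 | mirror image of 10 | O1[C@@H]2[C@@H](O)[C@H](O)[C@H]3O[C@@]3(COC(=O)c3ccccc3)[C@H]12
F3 | step 6 | 4-O-acetate of the mirror image of 10 | O1[C@@H]2[C@@H](OC(C)=O)[C@H](O)[C@H]3O[C@@]3(COC(=O)c3ccccc3)[C@H]12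
F4 | step 9 | [1α,6α:2β,3β-diepoxy-4-oxo-5β-(tert-butyldimethylsilyloxy)cyclohexyl]methyl benzoate | O1[C@H]2C(=O)[C@@H](O[Si](C)(C)C(C)(C)C)[C@@H]3O[C@]3(COC(=O)c3ccccc3)[C@@H]12
F5 | step 9 | [2α-acetoxy-1α,6α-epoxy-3β-hydroxy-4-oxo-5β-(tert-butyldimethylsilyloxy)cyclohexyl]methyl benzoate | O[C@H]1C(=O)[C@@H](O[Si](C)(C)C(C)(C)C)[C@@H]2O[C@]2(COC(=O)c2ccccc2)[C@@H]1OC(C)=O
F6 | step 9 | [2α,3β-diacetoxy-1α,6α-epoxy-4-oxo-5β-(tert-butyldimethylsilyloxy)cyclohexyl]methyl benzoate | CC(=O)O[C@H]1C(=O)[C@@H](O[Si](C)(C)C(C)(C)C)[C@@H]2O[C@]2(COC(=O)c2ccccc2)[C@@H]1OC(C)=O
F7 | step 9 | (2α,3β-diacetoxy-1α,6α-epoxy-5β-hydroxy-4-oxocyclohexyl)methyl benzoate | CC(=O)O[C@H]1C(=O)[C@@H](O)[C@@H]2O[C@]2(COC(=O)c2ccccc2)[C@@H]1OC(C)=O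
F8 | step 4 | 4-(hydroxymethyl)-4-(triethylsilyloxy)cyclohexa-2,5-dienone | O=C1C=CC(CO)(O[Si](CC)(CC)CC)C=C1
F9 | step 4 | meso 2β,3β:5β,6β-diepoxy-4-(hydroxymethyl)-4-(triethylsilyloxy)cyclohexanone (oxiranes cis to the hydroxymethyl group) | O1[C@H]2C(=O)[C@H]3O[C@H]3[C@@](O[Si](CC)(CC)CC)(CO)[C@@H]12
F0 | step 7 | none | none
F10 | step 2 | 1-oxaspiro[2.5]octa-4,7-dien-6-one | O=C1C=CC2(CO2)C=C1
A1 | alternative 1 | acyclic ketoaldehyde (C2 aldehyde, C1 ketone, 3-O-triethylsilyl, 4-O-tert-butyldimethylsilyl, 5,6-O-isopropylidene, 7-O-(4-methoxybenzyl)) | O=C[C@@H](O[Si](CC)(CC)CC)[C@H](O[Si](C)(C)C(C)(C)C)[C@H]1OC(C)(C)O[C@H]1C(=O)COCc1ccc(OC)cc1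
A2 | alternative 1 | cyclitol with cis C1,C2 diol and quaternary C1 | CC[Si](CC)(CC)O[C@H]1[C@H](O[Si](C)(C)C(C)(C)C)[C@H]2OC(C)(C)O[C@H]2[C@@](O)(COCc2ccc(OC)cc2)[C@@H]1O
A3 | alternative 2 | (2α,3β-diacetoxycyclohexa-4,6-dien-1-yl)methyl benzoate (C1=C6 and C4=C5 diene) | CC(=O)O[C@H]1C=CC=C(COC(=O)c2ccccc2)[C@@H]1OC(C)=O
A4 | alternative 2 | C1,C4 endoperoxide (α face) with C5=C6 alkene | CC(=O)O[C@H]1[C@H]2C=C[C@](COC(=O)c3ccccc3)(OO2)[C@@H]1OC(C)=O
A5 | alternative 2 | (2α,3β-diacetoxy-1α,6α:4α,5α-diepoxycyclohexyl)methyl benzoate | CC(=O)O[C@H]1[C@@H]2O[C@@H]2[C@@H]2O[C@]2(COC(=O)c2ccccc2)[C@@H]1OC(C)=O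
A6 | alternative 3 | benzoic acid | OC(=O)c1ccccc1
A7 | alternative 3 | (1S,2R)-1,2-dihydroxycyclohexa-3,5-diene-1-carboxylic acid | C1=CC=C[C@@](O)(C(=O)O)[C@@H]1O
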